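**Analysis of the target**

Target 43 is an ester. Its acyl part is the chain C1 (ester carbonyl) to C6, with methyl groups on C2, C4 and C6, a free hydroxyl on C3, a ketone at C5 and, on C6, a fully substituted 4-pyranone (ring A: C7 bonded to C6, C8–C11, ring oxygen between C7 and C11, ethyl C12–C13 on C11). Its alkoxy part is (4R,6R)-5-hydroxy-4,6-dimethylnonane-3,7-dione (C3'–C7'), whose carbinol carbon C5' carries two identical (R)-configured arms and is not a stereocentre. The acid holds four stereocentres, C2 (R), C3 (R), C4 (S) and C6 (S): C2-Me/C3-OH/C4-Me form an anti,anti triad, and C6 is separated from it by the C5 ketone. The alcohol holds C4' and C6' (both R), one methyl syn and one anti to the C5' oxygen. The molecule is base-sensitive throughout: C3–OH is β to an ester and a ketone, both ketones of the alkoxy part are β to the acyloxy group, and C4, C6, C4' and C6' are α to ketones, C6 being also allylic to ring A. The difficulties are the anti,anti triad, the acylation of a hindered β-hydroxy diketone, and the need to create the C5 ketone only at the end. The strategy rests on the 1,5-relation of C1 and the oxygen on C5: joined, they give a six-membered ring B (O5, C1–C5). On that ring the anti,anti triad is the cis,cis pattern, not the all-equatorial one: with the C5 side chain and the C4 methyl trans-diequatorial, the C2 methyl is equatorial and the C3 oxygen is axial between the two methyl groups. Each of these positions answers to a ring-based control element, C5 is a relay centre that ends as the ketone, and C6 is bought.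

**Retrosynthetic reasoning**

The last operations are kept free of base. Target 43 is the desilylation product of 42. The C5 ketone of 42 is made from carbinol 41 by oxidation, late, because once C5 is a ketone C6 is doubly activated. Carbinol 41 comes from bis-silyl ether 40 by selective loss of the more labile silyl group.

The ester C1–O bond of 40 is cut next, giving acid 27 and hydroxy diketone 38. This is the only bond that joins two fragments of comparable size, and both halves can be finished separately. The forward acylation has to join two hindered partners without β-elimination or retro-aldol cleavage of 38.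

Alcohol 38 is traced through silyl ether 37 and diol 36 to alkene 34. The C6'–H and C7'–O bonds are cut (a hydroboration, methyl anti to the C5' oxygen), then the C3'–ethyl bond (amide 33, from 32), then C4'–C5' (a syn aldol between imide 28 and enal 29, giving 31). The one syn and one anti relation of 38 thus come from two reactions of opposite and reliable sense.

Acid 27 is the ring-opened form of δ-lactone 24, in which the C1–O5 bond of ring B is restored. Lactone 24 is taken back through lactol 23 to methyl acetal 22. Carrying C1 as an acetal carbon and not as a lactone carbonyl protects it in every basic step and removes the risk of β-elimination of the axial C3 oxygen while ring A is built.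

Ring A of 22 is opened at its O–C11 bond to triketone 21, and the C7–C8 bond of its precursor 20 is cut to aldehyde 16 and diketone 18 (from 17). One carbon–carbon bond brings in six carbons; the centres formed at C7, C8 and C10 all become trigonal. The forward sequence must not disturb C6, which is α to the aldehyde and later to the C7 ketone.

Aldehyde 16 goes back through 15 and 14 to axial alcohol 13. Its C3–H bond is cut to ketone 12: in the chair, delivery of hydrogen along the equatorial trajectory gives the axial C3 oxygen that the triad demands. Ketone 12 comes from enone 11 by cutting the C1–OMe and C2–H bonds; with C3 as ketone, C2 can settle equatorial by enolisation.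

Enone 11 is cut at C4–C5 and O5–C1 into aldehyde 4 (C5–C7) and diene 9 (C1–C4). This is the central disconnection: it makes ring B and two stereocentres in one operation, and the C6 centre of 4 directs C5, which in turn fixes C4 through the ring.

Aldehyde 4 comes from hydroxy ester 1 through 2 and 3 without touching the stereocentre. Diene 9 comes from ketone 5 and formate 6 through 7 and 8.

**Alternatives that were turned down**

Alternative 1: C1–C5 is taken as a symmetrical unit and cut back to bis-allylic silyl ether A2. In the forward key step both alkenes of A2 are hydroborated and oxidised, each methyl group ending anti to the central oxygen, to give meso diol A1. In its favour, A1 has the anti,anti triad directly, in one operation from a very simple precursor, without the ketone detour at C3 that the ring route needs (steps 8 and 9); on this point it is stronger. Against it, A1 is meso, so its two ends must be told apart by an enantiotopic-group-selective step, which alone fixes the absolute configuration of the whole acid half. The C5–C6 bond and the C6 centre must then be made separately, next to a carbonyl and possibly with ring A already present, where C6 is labile. Two hydroborations on one molecule also compound any imperfect facial selectivity. The chosen route gives in exchange an absolute configuration bought with C6, a C5–C6 bond that exists from the start, and two chain ends that are different functional groups from the first step.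

Alternative 2: the O–C11 bond of ring A is cut in an otherwise complete acid half, so that open-chain triketone A4 is cyclodehydrated to pyranone ester A3. In its favour, the dehydration is dependable, ring A appears late, and C1 and O5 already carry their final protecting groups, so no lactone-opening sequence (steps 17–19) is needed; there it is stronger. Against it, the disconnection says nothing about the origin of the five stereocentres of A4, which would have to come from acyclic aldol control in the sense that is hardest for an anti,anti triad. A4 also has C6 α to a ketone and β to a silyloxy group during the dehydration, and the tert-butyl ester must later be cleaved by acid beside two silyl ethers. The same ring closure is used in the chosen route as step 16, on a substrate whose stereocentres are held in ring B, so its advantage is kept while the stereochemical problem is solved elsewhere.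

Alternative 3: the C2–C3 and C5–C6 bonds are both cut, leading to diol A6 and two molecules of allylic acetate A7. In the forward key step a chiral iridium catalyst oxidises A6 transiently and crotylates both ends to dienediol A5. In its favour, two carbon–carbon bonds and four stereocentres arise in one catalytic step from commodity chemicals, with no protecting group and no separate oxidation; for building the carbon skeleton this is clearly the shortest plan. Against it, the two carbinols and the two vinyl groups of A5 differ only in being syn or anti to the central methyl group, yet the target needs one carbinol kept (C3, anti to the C4 methyl) and the other oxidised (C5), and one vinyl group turned into the C1 acid and the other into C7 of ring A. That differentiation costs steps and rests on a small steric difference. The chosen route is longer at the start but gives C1 (acetal carbon), C3 (ring ketone), C5 (ring oxygen) and C7 (benzyl ether) four distinct functions from the key step on.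

Key step: step 7

Assumption: centres that later become trigonal (the anomeric C1 in 12–22, C7/C8/C10 in 20 and 21, C3 in 36) are carried as mixtures and drawn in one form; they have no bearing on 43.

**Route**

Step 1
Reactants: 1 methyl (S)-3-hydroxy-2-methylpropanoate
Product: 2 methyl (S)-3-(benzyloxy)-2-methylpropanoate
Conditions: BnOC(=NH)CCl3, TfOH (cat.), CH2Cl2/cyclohexane, 0 °C to rt
Reagents that add atoms: benzyl 2,2,2-trichloroacetimidate, N=C(OCc1ccccc1)C(Cl)(Cl)Cl
Why: Acid-catalysed O-benzylation with the trichloroacetimidate avoids base, so the α-stereocentre of the β-hydroxy ester should stay intact.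

Step 2
Reactants: 2 methyl (S)-3-(benzyloxy)-2-methylpropanoate
Product: 3 (R)-3-(benzyloxy)-2-methylpropan-1-ol
Conditions: LiAlH4, THF, 0 °C
Reagents that add atoms: none
Why: Hydride reduction of the ester; the stereocentre is not involved and the descriptor changes only because the priorities change.

Step 3
Reactants: 3 (R)-3-(benzyloxy)-2-methylpropan-1-ol
Product: 4 (S)-3-(benzyloxy)-2-methylpropanal
Conditions: (COCl)2, DMSO, CH2Cl2, −78 °C; Et3N, −78 to 0 °C
Reagents that add atoms: none
Why: Swern oxidation stops at the aldehyde; the α-stereocentre should be kept if the crude aldehyde is used at once without chromatography.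

Step 4
Reactants: 5 pentan-3-one; 6 ethyl formate
Product: 7 2-methyl-3-oxopentanal (enol form)
Conditions: NaH, EtOH (cat.), Et2O, 0 °C to rt; aq. HCl
Reagents that add atoms: none
Why: Crossed Claisen condensation (formylation) of the ketone enolate with a non-enolisable formate; the β-keto aldehyde should be obtained as its chelated enol.

Step 5
Reactants: 7 2-methyl-3-oxopentanal (enol form)
Product: 8 (E)-1-methoxy-2-methylpent-1-en-3-one
Conditions: Me2SO4, K2CO3, acetone, reflux
Reagents that add atoms: dimethyl sulfate, COS(=O)(=O)OC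
Why: O-Alkylation of the 1,3-dicarbonyl enolate at the formyl oxygen gives the vinylogous ester, the (E) isomer being the more stable one.

Step 6
Reactants: 8 (E)-1-methoxy-2-methylpent-1-en-3-one
Product: 9 (1E,3Z)-1-methoxy-2-methyl-3-(trimethylsilyloxy)penta-1,3-diene
Conditions: Me3SiOTf, Et3N, Et2O, 0 °C
Reagents that add atoms: trimethylsilyl trifluoromethanesulfonate, C[Si](C)(C)OS(=O)(=O)C(F)(F)F
Why: Soft enolisation and O-silylation of the ethyl ketone should give the (Z)-silyl enol ether and with it the 1-alkoxy-3-silyloxy diene.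

Step 7
Reactants: 4 (S)-3-(benzyloxy)-2-methylpropanal; 9 (1E,3Z)-1-methoxy-2-methyl-3-(trimethylsilyloxy)penta-1,3-diene
Product: 11 (2R,3R)-2-[(S)-1-(benzyloxy)propan-2-yl]-3,5-dimethyl-2,3-dihydro-4H-pyran-4-one, via open-chain aldol adduct 10 (not isolated)
Conditions: BF3·OEt2, CH2Cl2, −78 °C; then CF3CO2H, CH2Cl2, rt
Reagents that add atoms: none
Why: BF3 coordinates the aldehyde oxygen of 4, and the C4 terminus of silyl dienol ether 9 adds through an open, antiperiplanar transition state (Mukaiyama aldol), forming C4–C5 and giving hydroxy enone 10 after loss of the silyl group. Trifluoroacetic acid then promotes addition of the C5 hydroxyl to C1 of the vinylogous ester and loss of methanol, which forms the O5–C1 bond; the closest known reaction type is the Lewis acid-mediated cyclocondensation of 1-alkoxy-3-silyloxy dienes with aldehydes in its stepwise mode. The one ring closes by a 6-endo-trig oxa-conjugate addition followed by β-elimination. C5 is controlled by the C6 centre of 4 in the Felkin–Anh sense: the nucleophile approaches anti to the CH2OBn group and past hydrogen, which should give the C5–O/C6–Me syn relation. C4 is set relative to C5 by the open transition state, which should favour the anti aldol and hence the 2,3-trans ring; because C4 is α to the ring ketone, a cis isomer can also be equilibrated to the trans-diequatorial compound. The step needs Felkin over chelation control and trans over cis: BF3 has a single free coordination site and cannot bridge the aldehyde and benzyl ether oxygens, and the stepwise pathway avoids the endo cycloaddition that leads to the cis ring. C5 serves only as a relay and later becomes the ketone.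

Step 8
Reactants: 11 (2R,3R)-2-[(S)-1-(benzyloxy)propan-2-yl]-3,5-dimethyl-2,3-dihydro-4H-pyran-4-one
Product: 12 (2R,3R,5S,6S)-2-[(S)-1-(benzyloxy)propan-2-yl]-6-methoxy-3,5-dimethyloxan-4-one
Conditions: MeOH, CSA (cat.), rt; Et3N before concentration
Reagents that add atoms: methanol, CO
Why: Acid-catalysed conjugate addition of methanol to the vinylogous ester (acetal formation at C1, the reverse of the elimination in step 7, driven by methanol as solvent). C2, now α to the C3 ketone, should equilibrate through the enol to the equatorial methyl, cis to the C4 methyl, and the anomeric effect should favour the axial methoxy group.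

Step 9
Reactants: 12 (2R,3R,5S,6S)-2-[(S)-1-(benzyloxy)propan-2-yl]-6-methoxy-3,5-dimethyloxan-4-one
Product: 13 (2R,3S,4R,5R,6S)-2-[(S)-1-(benzyloxy)propan-2-yl]-6-methoxy-3,5-dimethyloxan-4-ol
Conditions: LiBH(s-Bu)3, THF, −78 °C; then H2O
Reagents that add atoms: none
Why: The hindered trialkylborohydride should attack the chair ketone along the equatorial trajectory, the axial face being screened by the axial C1 methoxy group and the axial hydrogen on C5. The C3 hydroxyl then ends axial and cis to both methyl groups, which is the anti,anti triad of the chain.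

Step 10
Reactants: 13 (2R,3S,4R,5R,6S)-2-[(S)-1-(benzyloxy)propan-2-yl]-6-methoxy-3,5-dimethyloxan-4-ol
Product: 14 (2R,3R,4R,5R,6S)-2-[(S)-1-(benzyloxy)propan-2-yl]-4-(tert-butyldimethylsilyloxy)-6-methoxy-3,5-dimethyloxane
Conditions: t-BuMe2SiOTf, 2,6-lutidine, CH2Cl2, −78 to 0 °C
Reagents that add atoms: tert-butyldimethylsilyl trifluoromethanesulfonate, CC(C)(C)[Si](C)(C)OS(=O)(=O)C(F)(F)F
Why: The silyl triflate with lutidine should silylate even a hindered axial secondary alcohol; acetal and benzyl ether are inert at low temperature.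

Step 11
Reactants: 14 (2R,3R,4R,5R,6S)-2-[(S)-1-(benzyloxy)propan-2-yl]-4-(tert-butyldimethylsilyloxy)-6-methoxy-3,5-dimethyloxane
Product: 15 (S)-2-[(2R,3R,4R,5R,6S)-4-(tert-butyldimethylsilyloxy)-6-methoxy-3,5-dimethyloxan-2-yl]propan-1-ol
Conditions: H2 (1 atm), Pd/C, EtOAc, rt
Reagents that add atoms: none
Why: Hydrogenolysis of the benzyl ether; the silyl ether and the methyl acetal should survive the neutral conditions.

Step 12
Reactants: 15 (S)-2-[(2R,3R,4R,5R,6S)-4-(tert-butyldimethylsilyloxy)-6-methoxy-3,5-dimethyloxan-2-yl]propan-1-ol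
Product: 16 (R)-2-[(2S,3R,4R,5R,6S)-4-(tert-butyldimethylsilyloxy)-6-methoxy-3,5-dimethyloxan-2-yl]propanal
Conditions: Dess–Martin periodinane, NaHCO3, CH2Cl2, 0 °C to rt
Reagents that add atoms: none
Why: Buffered Dess–Martin oxidation should give the α-branched aldehyde without epimerising C6; it is used directly.

Step 13
Reactants: 17 heptane-3,5-dione
Product: 18 4-methylheptane-3,5-dione
Conditions: MeI, K2CO3, acetone, reflux
Reagents that add atoms: iodomethane, CI
Why: C-Methylation of the β-diketone enolate under mild carbonate conditions.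

Step 14
Reactants: 16 (R)-2-[(2S,3R,4R,5R,6S)-4-(tert-butyldimethylsilyloxy)-6-methoxy-3,5-dimethyloxan-2-yl]propanal; 18 4-methylheptane-3,5-dione
Product: 20 (8S)-8-[(2R,3R,4R,5R,6S)-4-(tert-butyldimethylsilyloxy)-6-methoxy-3,5-dimethyloxan-2-yl]-7-hydroxy-4,6-dimethylnonane-3,5-dione (mixture at C4/C6/C7), via dilithium dianion 19 (not isolated)
Conditions: 18, LiN(i-Pr)2 (2 equiv), THF, 0 °C; then 16, −78 °C; AcOH quench
Reagents that add atoms: none
Why: β-Diketone dianion aldol: the terminal carbanion of 19, formed second, is the more nucleophilic site and should add to the aldehyde to form C7–C8. The new centres are of no consequence, and acetal and silyl ether are inert to the base.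

Step 15
Reactants: 20 (8S)-8-[(2R,3R,4R,5R,6S)-4-(tert-butyldimethylsilyloxy)-6-methoxy-3,5-dimethyloxan-2-yl]-7-hydroxy-4,6-dimethylnonane-3,5-dione
Product: 21 (8R)-8-[(2S,3R,4R,5R,6S)-4-(tert-butyldimethylsilyloxy)-6-methoxy-3,5-dimethyloxan-2-yl]-4,6-dimethylnonane-3,5,7-trione (enol tautomers)
Conditions: Dess–Martin periodinane, CH2Cl2, rt
Reagents that add atoms: none
Why: Dess–Martin oxidation of the β-hydroxy diketone should give the 1,3,5-triketone; C6 of the chain should hold because C8 and C10 are far more acidic.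

Step 16
Reactants: 21 (8R)-8-[(2S,3R,4R,5R,6S)-4-(tert-butyldimethylsilyloxy)-6-methoxy-3,5-dimethyloxan-2-yl]-4,6-dimethylnonane-3,5,7-trione
Product: 22 2-{(R)-1-[(2S,3R,4R,5R,6S)-4-(tert-butyldimethylsilyloxy)-6-methoxy-3,5-dimethyloxan-2-yl]ethyl}-6-ethyl-3,5-dimethyl-4H-pyran-4-one
Conditions: Ph3P, CCl4, 2,6-lutidine, THF, rt
Reagents that add atoms: none
Why: Cyclodehydration of a 1,3,5-triketone to the 4-pyranone: one enol oxygen is activated as its oxyphosphonium salt and displaced by the distal enol oxygen, closing the O–C11 bond of ring A. The buffered, nearly neutral medium should spare the acetal, the silyl ether and C6.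

Step 17
Reactants: 22 2-{(R)-1-[(2S,3R,4R,5R,6S)-4-(tert-butyldimethylsilyloxy)-6-methoxy-3,5-dimethyloxan-2-yl]ethyl}-6-ethyl-3,5-dimethyl-4H-pyran-4-one
Product: 23 (3R,4R,5R,6S)-4-(tert-butyldimethylsilyloxy)-6-[(R)-1-(6-ethyl-3,5-dimethyl-4-oxo-4H-pyran-2-yl)ethyl]-3,5-dimethyloxan-2-ol (both anomers)
Conditions: AcOH/THF/H2O, 40 °C
Reagents that add atoms: water, O
Why: Mild aqueous acid should hydrolyse the methyl acetal, which has no electron-withdrawing group on C2, while the hindered secondary silyl ether and ring A stay.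

Step 18
Reactants: 23 (3R,4R,5R,6S)-4-(tert-butyldimethylsilyloxy)-6-[(R)-1-(6-ethyl-3,5-dimethyl-4-oxo-4H-pyran-2-yl)ethyl]-3,5-dimethyloxan-2-ol
Product: 24 (3R,4R,5R,6S)-4-(tert-butyldimethylsilyloxy)-6-[(R)-1-(6-ethyl-3,5-dimethyl-4-oxo-4H-pyran-2-yl)ethyl]-3,5-dimethyloxan-2-one
Conditions: PhI(OAc)2, TEMPO (cat.), CH2Cl2, rt
Reagents that add atoms: none
Why: Oxoammonium (TEMPO) oxidation of the lactol to the δ-lactone under nearly neutral conditions, so the equatorial C2 methyl should be kept.

Step 19
Reactants: 24 (3R,4R,5R,6S)-4-(tert-butyldimethylsilyloxy)-6-[(R)-1-(6-ethyl-3,5-dimethyl-4-oxo-4H-pyran-2-yl)ethyl]-3,5-dimethyloxan-2-one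
Product: 27 (2R,3R,4R,5S,6R)-3-(tert-butyldimethylsilyloxy)-6-(6-ethyl-3,5-dimethyl-4-oxo-4H-pyran-2-yl)-2,4-dimethyl-5-(triethylsilyloxy)heptanoic acid, via lithium hydroxy carboxylate 25 (not isolated), via bis(triethylsilyl) derivative 26 (not isolated)
Conditions: LiOH, THF/H2O, 0 °C; evaporate; Et3SiOTf, 2,6-lutidine, CH2Cl2, −78 °C; K2CO3 (cat.), MeOH/H2O, 0 °C; pH 5 buffer
Reagents that add atoms: lithium hydroxide, [Li+].[OH-]; triethylsilyl trifluoromethanesulfonate, CC[Si](CC)(CC)OS(=O)(=O)C(F)(F)F
Why: Saponification gives carboxylate 25, which cannot relactonise. Silylation of both the carboxylate and the C5 hydroxyl before any acidification, then selective solvolysis of the labile silyl ester, should deliver the acid with C5–O protected.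

Step 20
Reactants: 28 (R)-4-benzyl-3-propanoyl-1,3-oxazolidin-2-one; 29 (E)-2-methylpent-2-enal
Product: 31 (R)-4-benzyl-3-[(2R,3R,E)-3-hydroxy-2,4-dimethylhept-4-enoyl]-1,3-oxazolidin-2-one, via (Z)-boron enolate 30 (not isolated)
Conditions: Bu2BOTf, i-Pr2NEt, CH2Cl2, −78 to 0 °C; then 29, −78 to 0 °C; pH 7 buffer, MeOH, H2O2
Reagents that add atoms: none
Why: Auxiliary-controlled boron aldol (Evans syn aldol): the (Z)-enolate reacts through a chair transition state on the face left open by the (R)-benzyl group, which should give the syn adduct with the (2R,3R) configuration.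

Step 21
Reactants: 31 (R)-4-benzyl-3-[(2R,3R,E)-3-hydroxy-2,4-dimethylhept-4-enoyl]-1,3-oxazolidin-2-one
Product: 32 (2R,3R,E)-3-hydroxy-N-methoxy-N,2,4-trimethylhept-4-enamide
Conditions: MeNH(OMe)·HCl, AlMe3, CH2Cl2, −20 to 0 °C; aq. KNaC4H4O6
Reagents that add atoms: N,O-dimethylhydroxylamine hydrochloride, CNOC.Cl
Why: Aluminium amide transamination of the β-hydroxy imide should give the Weinreb amide and release the auxiliary without epimerisation.

Step 22
Reactants: 32 (2R,3R,E)-3-hydroxy-N-methoxy-N,2,4-trimethylhept-4-enamide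
Product: 33 (2R,3R,E)-N-methoxy-N,2,4-trimethyl-3-(triethylsilyloxy)hept-4-enamide
Conditions: Et3SiCl, imidazole, DMF, rt
Reagents that add atoms: chlorotriethylsilane, CC[Si](CC)(CC)Cl
Why: Standard silylation of the carbinol that will later carry the acyl group; the triethylsilyl group can be removed at the end without base.

Step 23
Reactants: 33 (2R,3R,E)-N-methoxy-N,2,4-trimethyl-3-(triethylsilyloxy)hept-4-enamide
Product: 34 (4R,5R,E)-4,6-dimethyl-5-(triethylsilyloxy)non-6-en-3-one
Conditions: EtMgBr, THF, 0 °C; then H2O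
Reagents that add atoms: ethylmagnesium bromide, CC[Mg]Br
Why: Addition to the Weinreb amide stops at the chelated tetrahedral intermediate, so the ethyl ketone should form without over-addition or epimerisation.

Step 24
Reactants: 34 (4R,5R,E)-4,6-dimethyl-5-(triethylsilyloxy)non-6-en-3-one
Product: 36 4,6-dimethyl-5-(triethylsilyloxy)nonane-3,7-diol (4,5-syn-5,6-anti-6,7-anti; both C3 epimers), via diborylated adduct 35 (not isolated)
Conditions: BH3·THF (excess), THF, 0 °C to rt; then NaOH, H2O2, 0 °C
Reagents that add atoms: hydrogen peroxide, OO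
Why: Borane reduces the ketone and hydroborates the trisubstituted alkene. Syn addition to the (E)-alkene from the face opposite the C4 branch, in the conformer of least allylic strain, should place the new C6 methyl anti to the C5 oxygen (1,2-anti hydroboration of an allylic ether); both new carbinol centres are removed in the next step.

Step 25
Reactants: 36 4,6-dimethyl-5-(triethylsilyloxy)nonane-3,7-diol
Product: 37 (4R,6R)-4,6-dimethyl-5-(triethylsilyloxy)nonane-3,7-dione
Conditions: Dess–Martin periodinane, NaHCO3, CH2Cl2, rt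
Reagents that add atoms: none
Why: Double Dess–Martin oxidation under buffered conditions should keep both α-methyl centres.

Step 26
Reactants: 37 (4R,6R)-4,6-dimethyl-5-(triethylsilyloxy)nonane-3,7-dione
Product: 38 (4R,6R)-5-hydroxy-4,6-dimethylnonane-3,7-dione
Conditions: HF·pyridine, pyridine, THF, 0 °C
Reagents that add atoms: none
Why: Buffered fluoride removes the triethylsilyl group without base, so retro-aldol cleavage and β-elimination should not occur.

Step 27
Reactants: 27 (2R,3R,4R,5S,6R)-3-(tert-butyldimethylsilyloxy)-6-(6-ethyl-3,5-dimethyl-4-oxo-4H-pyran-2-yl)-2,4-dimethyl-5-(triethylsilyloxy)heptanoic acid; 38 (4R,6R)-5-hydroxy-4,6-dimethylnonane-3,7-dione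
Product: 40 (4R,6R)-4,6-dimethyl-3,7-dioxononan-5-yl (2R,3R,4R,5S,6R)-3-(tert-butyldimethylsilyloxy)-6-(6-ethyl-3,5-dimethyl-4-oxo-4H-pyran-2-yl)-2,4-dimethyl-5-(triethylsilyloxy)heptanoate, via mixed anhydride 39 (not isolated)
Conditions: 2,4,6-Cl3C6H2COCl, Et3N, THF, rt; then 38, DMAP, toluene, rt
Reagents that add atoms: none
Why: Yamaguchi esterification: the hindered aroyl group of the mixed anhydride directs DMAP to the aliphatic carbonyl, and the acylpyridinium ion should acylate the hindered secondary alcohol at room temperature.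

Step 28
Reactants: 40 (4R,6R)-4,6-dimethyl-3,7-dioxononan-5-yl (2R,3R,4R,5S,6R)-3-(tert-butyldimethylsilyloxy)-6-(6-ethyl-3,5-dimethyl-4-oxo-4H-pyran-2-yl)-2,4-dimethyl-5-(triethylsilyloxy)heptanoate
Product: 41 (4R,6R)-4,6-dimethyl-3,7-dioxononan-5-yl (2R,3R,4R,5S,6R)-3-(tert-butyldimethylsilyloxy)-6-(6-ethyl-3,5-dimethyl-4-oxo-4H-pyran-2-yl)-5-hydroxy-2,4-dimethylheptanoate
Conditions: HF·pyridine, pyridine, THF, 0 °C
Reagents that add atoms: none
Why: A triethylsilyl ether is cleaved much faster than the hindered tert-butyldimethylsilyl ether by buffered HF·pyridine, so only C5–O should be freed.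

Step 29
Reactants: 41 (4R,6R)-4,6-dimethyl-3,7-dioxononan-5-yl (2R,3R,4R,5S,6R)-3-(tert-butyldimethylsilyloxy)-6-(6-ethyl-3,5-dimethyl-4-oxo-4H-pyran-2-yl)-5-hydroxy-2,4-dimethylheptanoate
Product: 42 (4R,6R)-4,6-dimethyl-3,7-dioxononan-5-yl (2R,3R,4S,6S)-3-(tert-butyldimethylsilyloxy)-6-(6-ethyl-3,5-dimethyl-4-oxo-4H-pyran-2-yl)-2,4-dimethyl-5-oxoheptanoate
Conditions: Dess–Martin periodinane, NaHCO3, CH2Cl2, 0 °C to rt
Reagents that add atoms: none
Why: Buffered Dess–Martin oxidation creates the C5 ketone last, so the now doubly activated C6 and the C4 centre are never exposed to base.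

Step 30
Reactants: 42 (4R,6R)-4,6-dimethyl-3,7-dioxononan-5-yl (2R,3R,4S,6S)-3-(tert-butyldimethylsilyloxy)-6-(6-ethyl-3,5-dimethyl-4-oxo-4H-pyran-2-yl)-2,4-dimethyl-5-oxoheptanoate
Product: 43 (4R,6R)-4,6-dimethyl-3,7-dioxononan-5-yl (2R,3R,4S,6S)-6-(6-ethyl-3,5-dimethyl-4-oxo-4H-pyran-2-yl)-3-hydroxy-2,4-dimethyl-5-oxoheptanoate
Conditions: aq. HF, MeCN, 0 °C to rt
Reagents that add atoms: none
Why: Acidic fluoride removes the last silyl ether; acidic conditions should avoid retro-aldol cleavage, loss of the acyloxy group and epimerisation.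

**Compound list**

1 | methyl (S)-3-hydroxy-2-methylpropanoate | COC(=O)[C@@H](C)CO | starting material
2 | methyl (S)-3-(benzyloxy)-2-methylpropanoate | COC(=O)[C@@H](C)COCc1ccccc1 | intermediate
3 | (R)-3-(benzyloxy)-2-methylpropan-1-ol | OC[C@@H](C)COCc1ccccc1 | intermediate
4 | (S)-3-(benzyloxy)-2-methylpropanal | O=C[C@@H](C)COCc1ccccc1 | intermediate
5 | pentan-3-one | CCC(=O)CC | starting material
6 | ethyl formate | CCOC=O | starting material
7 | 2-methyl-3-oxopentanal, drawn as its enol 1-hydroxy-2-methylpent-1-en-3-one | CCC(=O)C(C)=CO | intermediate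
8 | (E)-1-methoxy-2-methylpent-1-en-3-one | CCC(=O)/C(C)=C/OC | intermediate
9 | (1E,3Z)-1-methoxy-2-methyl-3-(trimethylsilyloxy)penta-1,3-diene | C/C=C(O[Si](C)(C)C)/C(C)=C/OC | intermediate
10 | (1E,4R,5R,6S)-7-(benzyloxy)-5-hydroxy-1-methoxy-2,4,6-trimethylhept-1-en-3-one | CO/C=C(\C)C(=O)[C@H](C)[C@H](O)[C@@H](C)COCc1ccccc1 | intermediate
11 | (2R,3R)-2-[(S)-1-(benzyloxy)propan-2-yl]-3,5-dimethyl-2,3-dihydro-4H-pyran-4-one (2,3-trans) | C1=C(C)C(=O)[C@H](C)[C@H](O1)[C@@H](C)COCc2ccccc2 | intermediate
12 | (2R,3R,5S,6S)-2-[(S)-1-(benzyloxy)propan-2-yl]-6-methoxy-3,5-dimethyloxan-4-one (methoxy axial; both methyls and the side chain equatorial) | CO[C@@H]1[C@H](C)C(=O)[C@H](C)[C@H](O1)[C@@H](C)COCc2ccccc2 | intermediate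
13 | (2R,3S,4R,5R,6S)-2-[(S)-1-(benzyloxy)propan-2-yl]-6-methoxy-3,5-dimethyloxan-4-ol (hydroxyl axial, cis to both methyls) | CO[C@@H]1[C@H](C)[C@H](O)[C@H](C)[C@H](O1)[C@@H](C)COCc2ccccc2 | intermediate
14 | (2R,3R,4R,5R,6S)-2-[(S)-1-(benzyloxy)propan-2-yl]-4-(tert-butyldimethylsilyloxy)-6-methoxy-3,5-dimethyloxane | CO[C@@H]1[C@H](C)[C@H](O[Si](C)(C)C(C)(C)C)[C@H](C)[C@H](O1)[C@@H](C)COCc2ccccc2 | intermediate
15 | (S)-2-[(2R,3R,4R,5R,6S)-4-(tert-butyldimethylsilyloxy)-6-methoxy-3,5-dimethyloxan-2-yl]propan-1-ol | CO[C@@H]1[C@H](C)[C@H](O[Si](C)(C)C(C)(C)C)[C@H](C)[C@H](O1)[C@@H](C)CO | intermediate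
16 | (R)-2-[(2S,3R,4R,5R,6S)-4-(tert-butyldimethylsilyloxy)-6-methoxy-3,5-dimethyloxan-2-yl]propanal | CO[C@@H]1[C@H](C)[C@H](O[Si](C)(C)C(C)(C)C)[C@H](C)[C@H](O1)[C@@H](C)C=O | intermediate
17 | heptane-3,5-dione | CCC(=O)CC(=O)CC | starting material
18 | 4-methylheptane-3,5-dione | CCC(=O)C(C)C(=O)CC | intermediate
19 | dilithium 4-methylhepta-2,4-diene-3,5-diolate (dianion of 18) | [Li+].[Li+].CC=C([O-])C(C)=C([O-])CC | intermediate
20 | (8S)-8-[(2R,3R,4R,5R,6S)-4-(tert-butyldimethylsilyloxy)-6-methoxy-3,5-dimethyloxan-2-yl]-7-hydroxy-4,6-dimethylnonane-3,5-dione (mixture at C4, C6, C7) | CO[C@@H]1[C@H](C)[C@H](O[Si](C)(C)C(C)(C)C)[C@H](C)[C@H](O1)[C@@H](C)C(O)C(C)C(=O)C(C)C(=O)CC | intermediate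
21 | (8R)-8-[(2S,3R,4R,5R,6S)-4-(tert-butyldimethylsilyloxy)-6-methoxy-3,5-dimethyloxan-2-yl]-4,6-dimethylnonane-3,5,7-trione (mixture at C4, C6; enol tautomers) | CO[C@@H]1[C@H](C)[C@H](O[Si](C)(C)C(C)(C)C)[C@H](C)[C@H](O1)[C@@H](C)C(=O)C(C)C(=O)C(C)C(=O)CC | intermediate
22 | 2-{(R)-1-[(2S,3R,4R,5R,6S)-4-(tert-butyldimethylsilyloxy)-6-methoxy-3,5-dimethyloxan-2-yl]ethyl}-6-ethyl-3,5-dimethyl-4H-pyran-4-one | CO[C@@H]1[C@H](C)[C@H](O[Si](C)(C)C(C)(C)C)[C@H](C)[C@H](O1)[C@@H](C)c2oc(CC)c(C)c(=O)c2C | intermediate
23 | (3R,4R,5R,6S)-4-(tert-butyldimethylsilyloxy)-6-[(R)-1-(6-ethyl-3,5-dimethyl-4-oxo-4H-pyran-2-yl)ethyl]-3,5-dimethyloxan-2-ol (both anomers) | OC1[C@H](C)[C@H](O[Si](C)(C)C(C)(C)C)[C@H](C)[C@H](O1)[C@@H](C)c2oc(CC)c(C)c(=O)c2C | intermediate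
24 | (3R,4R,5R,6S)-4-(tert-butyldimethylsilyloxy)-6-[(R)-1-(6-ethyl-3,5-dimethyl-4-oxo-4H-pyran-2-yl)ethyl]-3,5-dimethyloxan-2-one | O=C1[C@H](C)[C@H](O[Si](C)(C)C(C)(C)C)[C@H](C)[C@H](O1)[C@@H](C)c2oc(CC)c(C)c(=O)c2C | intermediate
25 | lithium (2R,3R,4R,5S,6R)-3-(tert-butyldimethylsilyloxy)-6-(6-ethyl-3,5-dimethyl-4-oxo-4H-pyran-2-yl)-5-hydroxy-2,4-dimethylheptanoate | [Li+].[O-]C(=O)[C@H](C)[C@H](O[Si](C)(C)C(C)(C)C)[C@H](C)[C@H](O)[C@@H](C)c1oc(CC)c(C)c(=O)c1C | intermediate
26 | triethylsilyl (2R,3R,4R,5S,6R)-3-(tert-butyldimethylsilyloxy)-6-(6-ethyl-3,5-dimethyl-4-oxo-4H-pyran-2-yl)-2,4-dimethyl-5-(triethylsilyloxy)heptanoate | CC[Si](CC)(CC)OC(=O)[C@H](C)[C@H](O[Si](C)(C)C(C)(C)C)[C@H](C)[C@H](O[Si](CC)(CC)CC)[C@@H](C)c1oc(CC)c(C)c(=O)c1C | intermediate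
27 | (2R,3R,4R,5S,6R)-3-(tert-butyldimethylsilyloxy)-6-(6-ethyl-3,5-dimethyl-4-oxo-4H-pyran-2-yl)-2,4-dimethyl-5-(triethylsilyloxy)heptanoic acid | OC(=O)[C@H](C)[C@H](O[Si](C)(C)C(C)(C)C)[C@H](C)[C@H](O[Si](CC)(CC)CC)[C@@H](C)c1oc(CC)c(C)c(=O)c1C | intermediate
28 | (R)-4-benzyl-3-propanoyl-1,3-oxazolidin-2-one | CCC(=O)N1[C@H](Cc2ccccc2)COC1=O | starting material
29 | (E)-2-methylpent-2-enal | CC/C=C(\C)C=O | starting material
30 | (R)-4-benzyl-3-[(Z)-1-(dibutylboryloxy)prop-1-en-1-yl]-1,3-oxazolidin-2-one | CCCCB(CCCC)O/C(=C\C)N1[C@H](Cc2ccccc2)COC1=O | intermediate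
31 | (R)-4-benzyl-3-[(2R,3R,E)-3-hydroxy-2,4-dimethylhept-4-enoyl]-1,3-oxazolidin-2-one | O=C([C@H](C)[C@@H](O)/C(C)=C/CC)N1[C@H](Cc2ccccc2)COC1=O | intermediate
32 | (2R,3R,E)-3-hydroxy-N-methoxy-N,2,4-trimethylhept-4-enamide | CON(C)C(=O)[C@H](C)[C@@H](O)/C(C)=C/CC | intermediate
33 | (2R,3R,E)-N-methoxy-N,2,4-trimethyl-3-(triethylsilyloxy)hept-4-enamide | CON(C)C(=O)[C@H](C)[C@@H](O[Si](CC)(CC)CC)/C(C)=C/CC | intermediate
34 | (4R,5R,E)-4,6-dimethyl-5-(triethylsilyloxy)non-6-en-3-one | CCC(=O)[C@H](C)[C@@H](O[Si](CC)(CC)CC)/C(C)=C/CC | intermediate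
35 | diborylated adduct of 34 (C3 alkoxyborane, C7 alkylborane; mixture at C3) | CCC(OB)[C@H](C)[C@@H](O[Si](CC)(CC)CC)[C@@H](C)[C@@H](B)CC | intermediate
36 | 4,6-dimethyl-5-(triethylsilyloxy)nonane-3,7-diol (4,5-syn, 5,6-anti, 6,7-anti; both C3 epimers) | CCC(O)[C@H](C)[C@@H](O[Si](CC)(CC)CC)[C@@H](C)[C@@H](O)CC | intermediate
37 | (4R,6R)-4,6-dimethyl-5-(triethylsilyloxy)nonane-3,7-dione | CCC(=O)[C@H](C)C(O[Si](CC)(CC)CC)[C@@H](C)C(=O)CC | intermediate
38 | (4R,6R)-5-hydroxy-4,6-dimethylnonane-3,7-dione | CCC(=O)[C@H](C)C(O)[C@@H](C)C(=O)CC | intermediate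
39 | mixed anhydride of acid 27 with 2,4,6-trichlorobenzoic acid | O=C(OC(=O)c1c(Cl)cc(Cl)cc1Cl)[C@H](C)[C@H](O[Si](C)(C)C(C)(C)C)[C@H](C)[C@H](O[Si](CC)(CC)CC)[C@@H](C)c1oc(CC)c(C)c(=O)c1C | intermediate
40 | (4R,6R)-4,6-dimethyl-3,7-dioxononan-5-yl (2R,3R,4R,5S,6R)-3-(tert-butyldimethylsilyloxy)-6-(6-ethyl-3,5-dimethyl-4-oxo-4H-pyran-2-yl)-2,4-dimethyl-5-(triethylsilyloxy)heptanoate | CCC(=O)[C@H](C)C(OC(=O)[C@H](C)[C@H](O[Si](C)(C)C(C)(C)C)[C@H](C)[C@H](O[Si](CC)(CC)CC)[C@@H](C)c1oc(CC)c(C)c(=O)c1C)[C@@H](C)C(=O)CC | intermediate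
41 | (4R,6R)-4,6-dimethyl-3,7-dioxononan-5-yl (2R,3R,4R,5S,6R)-3-(tert-butyldimethylsilyloxy)-6-(6-ethyl-3,5-dimethyl-4-oxo-4H-pyran-2-yl)-5-hydroxy-2,4-dimethylheptanoate | CCC(=O)[C@H](C)C(OC(=O)[C@H](C)[C@H](O[Si](C)(C)C(C)(C)C)[C@H](C)[C@H](O)[C@@H](C)c1oc(CC)c(C)c(=O)c1C)[C@@H](C)C(=O)CC | intermediate
42 | (4R,6R)-4,6-dimethyl-3,7-dioxononan-5-yl (2R,3R,4S,6S)-3-(tert-butyldimethylsilyloxy)-6-(6-ethyl-3,5-dimethyl-4-oxo-4H-pyran-2-yl)-2,4-dimethyl-5-oxoheptanoate | CCC(=O)[C@H](C)C(OC(=O)[C@H](C)[C@H](O[Si](C)(C)C(C)(C)C)[C@H](C)C(=O)[C@@H](C)c1oc(CC)c(C)c(=O)c1C)[C@@H](C)C(=O)CC | intermediate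
43 | (4R,6R)-4,6-dimethyl-3,7-dioxononan-5-yl (2R,3R,4S,6S)-6-(6-ethyl-3,5-dimethyl-4-oxo-4H-pyran-2-yl)-3-hydroxy-2,4-dimethyl-5-oxoheptanoate | CCC(=O)[C@H](C)C(OC(=O)[C@H](C)[C@H](O)[C@H](C)C(=O)[C@@H](C)c1oc(CC)c(C)c(=O)c1C)[C@@H](C)C(=O)CC | target

**Step count and risks**

Total: 30 steps. Longest linear sequence: 19 steps (steps 1–3, 7–12, 14–19, 27–30). The side branches are steps 4–6 (diene 9), step 13 (diketone 18) and steps 20–26 (alcohol 38).

Step 7 (key step). Facial control at the aldehyde may be incomplete (addition in the anti-Felkin sense), a concerted cycloaddition may compete and lead to the cis ring, and 4 may enolise and lose optical purity. Fallback: a boron aldol through a closed transition state. Enone 8 would be converted with c-Hex2BCl and Et3N into its (E)-enol borinate, dicyclohexyl{[(2E,4E)-5-methoxy-4-methylpenta-2,4-dien-3-yl]oxy}borane F1. F1 should add to 4 through a chair transition state in the anti and Felkin sense and give adduct 10 after oxidative work-up. Treatment with CF3CO2H as in step 7 then closes the ring. The fallback sets out from 8 and 4 and returns at 10, and from there at 11.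

Step 8. The addition of methanol is an equilibrium and may stop short or revert on concentration, and C2 may not settle fully on the equatorial side. Fallback from 11: 1,2-reduction with NaBH4/CeCl3·7H2O (Luche) to the allylic alcohol (2R,3S,4S)-2-[(S)-1-(benzyloxy)propan-2-yl]-3,5-dimethyl-3,4-dihydro-2H-pyran-4-ol F2. Its enol ether, now isolated from the carbonyl, adds methanol under Ph3P·HBr catalysis to give the methyl glycoside 2-[(S)-1-(benzyloxy)propan-2-yl]-6-methoxy-3,5-dimethyloxan-4-ol with equatorial hydroxyl F3. Dess–Martin oxidation of F3 and brief equilibration of C2 with CSA in methanol returns to the route at 12.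

Step 9. Hydride delivery may lose facial selectivity if a twist conformer reacts, and enolisation with loss of methoxide may compete.

Step 14. The dianion may act as a base, enolising 16 and epimerising C6; the hindered secondary carbanion may add slowly; and the adduct may undergo retro-aldol cleavage. Fallback from 16 and 5: aldol addition of 5 to propanal (LiN(i-Pr)2) gives 5-hydroxy-4-methylheptan-3-one F4, silylated to 4-methyl-5-(triethylsilyloxy)heptan-3-one F5. The kinetic lithium enolate of F5, formed at its methylene group, adds to 16 to give the silyl-protected adduct F6. Methanolysis with pyridinium 4-toluenesulfonate gives diol F7, and double Dess–Martin oxidation returns to the route at 21.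

Step 19. Relactonisation may outrun silylation of the C5 hydroxyl, and hydroxide may cause β-elimination of the axial silyloxy group from the lactone. Fallback from 23, bypassing 24: propane-1,3-dithiol and BF3·OEt2 open the lactol to the dithiane with free C5 hydroxyl F8. Et3SiOTf and 2,6-lutidine give the silyl ether F9, MeI and CaCO3 in aqueous MeCN release the aldehyde F10, and oxidation with NaClO2, NaH2PO4 and 2-methylbut-2-ene returns to the route at 27.

Step 27. The amine bases may cause β-elimination or retro-aldol cleavage of 38 or of the β-acyloxy ketone product and epimerisation α to the ketones; acyl transfer between two hindered partners may be slow or occur from the wrong carbonyl of 39. Fallback from 36 and 27: the ketones of the alcohol partner are masked as protected carbinols. Diol 36 is converted with 4-methoxybenzyl 2,2,2-trichloroacetimidate and catalytic CSA into the bis(4-methoxybenzyl) ether F11, and HF·pyridine frees the central carbinol F12. Yamaguchi esterification with 27 gives ester F13, 2,3-dichloro-5,6-dicyano-1,4-benzoquinone removes both benzyl-type ethers to give diol F14, and HF·pyridine removes the triethylsilyl group to give triol F15. Dess–Martin oxidation of the three carbinols returns to the route at 42.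

**Further compounds**

F1 | step 7 | dicyclohexyl{[(2E,4E)-5-methoxy-4-methylpenta-2,4-dien-3-yl]oxy}borane | C/C=C(/OB(C1CCCCC1)C1CCCCC1)\C(C)=C\OC
F2 | step 8 | (2R,3S,4S)-2-[(S)-1-(benzyloxy)propan-2-yl]-3,5-dimethyl-3,4-dihydro-2H-pyran-4-ol | C1=C(C)[C@@H](O)[C@H](C)[C@H](O1)[C@@H](C)COCc2ccccc2
F3 | step 8 | 2-[(S)-1-(benzyloxy)propan-2-yl]-6-methoxy-3,5-dimethyloxan-4-ol, hydroxyl equatorial, mixture at the methyl-bearing carbon next to the acetal | CO[C@@H]1C(C)[C@@H](O)[C@H](C)[C@H](O1)[C@@H](C)COCc2ccccc2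
F4 | step 14 | 5-hydroxy-4-methylheptan-3-one (diastereomer mixture) | CCC(=O)C(C)C(O)CC
F5 | step 14 | 4-methyl-5-(triethylsilyloxy)heptan-3-one | CCC(=O)C(C)C(O[Si](CC)(CC)CC)CC
F6 | step 14 | 8-[4-(tert-butyldimethylsilyloxy)-6-methoxy-3,5-dimethyloxan-2-yl]-7-hydroxy-4,6-dimethyl-3-(triethylsilyloxy)nonan-5-one (ring and C8 as in 20) | CO[C@@H]1[C@H](C)[C@H](O[Si](C)(C)C(C)(C)C)[C@H](C)[C@H](O1)[C@@H](C)C(O)C(C)C(=O)C(C)C(O[Si](CC)(CC)CC)CC
F7 | step 14 | 8-[4-(tert-butyldimethylsilyloxy)-6-methoxy-3,5-dimethyloxan-2-yl]-3,7-dihydroxy-4,6-dimethylnonan-5-one (ring and C8 as in 20) | CO[C@@H]1[C@H](C)[C@H](O[Si](C)(C)C(C)(C)C)[C@H](C)[C@H](O1)[C@@H](C)C(O)C(C)C(=O)C(C)C(O)CC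
F8 | step 19 | 1,3-dithiane of the open-chain C1 aldehyde with free C5 hydroxyl (chain as in 25) | S1CCCSC1[C@H](C)[C@H](O[Si](C)(C)C(C)(C)C)[C@H](C)[C@H](O)[C@@H](C)c2oc(CC)c(C)c(=O)c2C
F9 | step 19 | C5 triethylsilyl ether of F8 | S1CCCSC1[C@H](C)[C@H](O[Si](C)(C)C(C)(C)C)[C@H](C)[C@H](O[Si](CC)(CC)CC)[C@@H](C)c2oc(CC)c(C)c(=O)c2C
F10 | step 19 | (2R,3R,4R,5S,6R)-3-(tert-butyldimethylsilyloxy)-6-(6-ethyl-3,5-dimethyl-4-oxo-4H-pyran-2-yl)-2,4-dimethyl-5-(triethylsilyloxy)heptanal | O=C[C@H](C)[C@H](O[Si](C)(C)C(C)(C)C)[C@H](C)[C@H](O[Si](CC)(CC)CC)[C@@H](C)c1oc(CC)c(C)c(=O)c1C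
F11 | step 27 | 3,7-bis(4-methoxybenzyl) ether of diol 36 | CCC(OCc1ccc(OC)cc1)[C@H](C)[C@@H](O[Si](CC)(CC)CC)[C@@H](C)[C@@H](OCc1ccc(OC)cc1)CC
F12 | step 27 | 3,7-bis(4-methoxybenzyloxy)-4,6-dimethylnonan-5-ol (configuration as in 36) | CCC(OCc1ccc(OC)cc1)[C@H](C)[C@@H](O)[C@@H](C)[C@@H](OCc1ccc(OC)cc1)CC
F13 | step 27 | ester of acid 27 with alcohol F12 | CCC(OCc1ccc(OC)cc1)[C@H](C)[C@@H](OC(=O)[C@H](C)[C@H](O[Si](C)(C)C(C)(C)C)[C@H](C)[C@H](O[Si](CC)(CC)CC)[C@@H](C)c1oc(CC)c(C)c(=O)c1C)[C@@H](C)[C@@H](OCc1ccc(OC)cc1)CC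
F14 | step 27 | 3,7-dihydroxy ester obtained from F13 | CCC(O)[C@H](C)[C@@H](OC(=O)[C@H](C)[C@H](O[Si](C)(C)C(C)(C)C)[C@H](C)[C@H](O[Si](CC)(CC)CC)[C@@H](C)c1oc(CC)c(C)c(=O)c1C)[C@@H](C)[C@@H](O)CC
F15 | step 27 | triol ester obtained from F14 (C5 hydroxyl of the acyl chain free) | CCC(O)[C@H](C)[C@@H](OC(=O)[C@H](C)[C@H](O[Si](C)(C)C(C)(C)C)[C@H](C)[C@H](O)[C@@H](C)c1oc(CC)c(C)c(=O)c1C)[C@@H](C)[C@@H](O)CC
A1 | alternative 1 | meso anti,anti-3-(tert-butyldimethylsilyloxy)-2,4-dimethylpentane-1,5-diol | OC[C@H](C)[C@H](O[Si](C)(C)C(C)(C)C)[C@H](C)CO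
A2 | alternative 1 | tert-butyl[(2,4-dimethylpenta-1,4-dien-3-yl)oxy]dimethylsilane | C=C(C)C(O[Si](C)(C)C(C)(C)C)C(C)=C
A3 | alternative 2 | tert-butyl ester of the pyranone acid half with C3–O tert-butyldimethylsilyl and C5–O triethylsilyl | CC(C)(C)OC(=O)[C@H](C)[C@H](O[Si](C)(C)C(C)(C)C)[C@H](C)[C@@H](O[Si](CC)(CC)CC)[C@@H](C)c1oc(CC)c(C)c(=O)c1C
A4 | alternative 2 | open-chain C7/C9/C11 triketone precursor of A3 | CC(C)(C)OC(=O)[C@H](C)[C@H](O[Si](C)(C)C(C)(C)C)[C@H](C)[C@@H](O[Si](CC)(CC)CC)[C@@H](C)C(=O)C(C)C(=O)C(C)C(=O)CC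
A5 | alternative 3 | (3S,4S,6S,7S)-3,5,7-trimethylnona-1,8-diene-4,6-diol | C=C[C@H](C)[C@H](O)C(C)[C@@H](O)[C@@H](C)C=C
A6 | alternative 3 | 2-methylpropane-1,3-diol | CC(CO)CO
A7 | alternative 3 | but-3-en-2-yl acetate | CC(OC(C)=O)C=C
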